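The flask gets 1.50 times the G of the teal run, on the same 1.7 M of E and with the same 6.0 h feed.

| flask | E | G | remark | time |
|---|---|---|---|---|
| teal | 1.7 M | 0.80 equiv (fed, over 6.0 h) | run made earlier; the fed solution adds 0.20 times the starting volume |  |
| flask | 1.7 M | 1.20 equiv (fed, over 6.0 h) | the fed solution adds 0.20 times the starting volume | 8.0 d |

- teal (time / d: X / %): 0.500: 13; 1.04: 22; 2.00: 21; 5.00: 1

(scatter of a reading: 1.5 percentage points)

- charges are per starting volume, the dose included; the dosed solution carries all of it
- at the start none of E is in solution
- a reading or a percentage of X counts all its forms, free or not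

1. time up to 8.0 d at which X stands highest
2. the amount of X, in percent of the E charged, at that time

In the teal run G is the smaller charge, at 0.80 equiv, so you may treat it as the limiting reagent. The highest reading of X there is 22% at 1.04 d. Divide that reading by the charge of G and you have Y, the top of X per equivalent of G charged: 27.5% of the E charged. My own reckoning carries Y unchanged from the teal run to the flask and multiplies it by 1.20 equiv, which puts the flask's top near 33.0%, with the 1.5 percentage points scatter of a reading behind it. Y gives a height, not a time.

The forecast says 28% at 1.6 d, which is lower than my reckoning. Its ground is that “G outlasts E and formation holds up longer and somewhat faster”.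

The flask gives 33.2% at 1.89 d, higher and later than the forecast.

    J + G → X (k = 1.30 L mol⁻¹ h⁻¹)
    J + 2 G → D (k = 1.10 L² mol⁻² h⁻¹)
    Z ⇌ X, rate k3*(cs3 - [X]) while solid is left; crystals form when [X] > cs3 (solubility = 0.110 M, k = 0.550 h⁻¹)
    E ⇌ J, rate k4*(cs4 - [J]) while solid is left; crystals form when [J] > cs4 (solubility = 0.790 M, k = 0.0430 h⁻¹)
    X → Q (k = 0.0640 h⁻¹)

Per equivalent of G the flask holds 27.7% at its top, against the 27.5% of Y, and at that top G stands at 1.84% of its own charge. Now take the neighbouring flask, the same but with 0.480 equiv of G. Y gives 13.2%, and the neighbouring flask gives 19.6%, which is 40.8% per equivalent, more than Y. Each D takes two G in the scheme, and at 8.00 d D stands at 7.36% in the neighbouring flask, against 30.6% in the flask.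

The readings are calculated from invented constants; scatter was added.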